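The coumarin is opened at its C3=C4 double bond and its O1–C2 lactone bond, giving a salicylaldehyde and a dihydropyranonylacetic ester. The aldehyde carbon C4 is traced back to a methyl group: with CH3 on C4a, ring A is a 2,4,6-trimethylresorcinol with a mirror plane through C8 and C5, so the methyls on C4a and C6 are equivalent, each para to one hydroxyl (O1 or O7) and next to the C5 hydroxypropyl chain. A double DDQ oxidation converts either one into the aldehyde, caught as an isochroman lactol by the side-chain oxygen. The precursor is the unprotected, symmetric 5-[(S)-2-hydroxypropyl]-2,4,6-trimethylresorcinol.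

Key step: step 5

Remark on the chemistry: the lactol made in the key step is assumed to exchange in solution with its open hydroxy aldehyde and, by loss of water, with the alkoxy quinone methide that precedes it; all three share one oxidation level and should enter the last step alike (locants O1 to C8a are those of the coumarin).

Step 1
Reactants: 1 2,4-dibromomesitylene
Product: 2 1,3-dimethoxy-2,4,6-trimethylbenzene
Conditions: NaOMe (6 equiv), CuI (20 mol %), DMF/MeOH, 110 °C
Reagents that add atoms: sodium methoxide, C[O-].[Na+]
Why: Ullmann-type copper-catalysed methoxylation of an aryl bromide tolerates two ortho substituents and meets no competing functional group here, so both bromides should be exchanged for methoxy groups.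

Step 2
Reactants: 2 1,3-dimethoxy-2,4,6-trimethylbenzene
Product: 3 1-bromo-3,5-dimethoxy-2,4,6-trimethylbenzene
Conditions: Br2 (1.05 equiv), CH2Cl2, 0 °C, dark
Reagents that add atoms: bromine, BrBr
Why: Electrophilic aromatic bromination can only take the single ring C–H, which is activated by two ortho methyl groups and one para methyl group, and cold, dark, ionic conditions disfavour radical benzylic bromination.

Step 3
Reactants: 3 1-bromo-3,5-dimethoxy-2,4,6-trimethylbenzene; 4 (S)-propylene oxide
Product: 6 (2S)-1-(3,5-dimethoxy-2,4,6-trimethylphenyl)propan-2-ol, via arylmagnesium bromide 5 (not isolated)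
Conditions: Mg, THF, reflux; CuI (10 mol %), then 4, −30 °C → rt; 1 M aq. HCl
Reagents that add atoms: none
Why: The Grignard reagent should form as mesitylmagnesium bromide does, and the CuI-catalysed SN2 opening of the terminal epoxide occurs at the unsubstituted CH2, so the stereocentre of 4 is not touched and the carbinol is S.

Step 4
Reactants: 6 (2S)-1-(3,5-dimethoxy-2,4,6-trimethylphenyl)propan-2-ol
Product: 7 5-[(2S)-2-hydroxypropyl]-2,4,6-trimethylbenzene-1,3-diol
Conditions: BBr3 (4 equiv), CH2Cl2, −78 → 0 °C; MeOH, then H2O
Reagents that add atoms: none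
Why: BBr3 ether cleavage should remove both methyl groups at low temperature, since the methoxy groups are twisted out of the ring plane by their ortho methyl neighbours and are therefore basic, while the secondary alcohol is held as a borate that methanol releases with its C–O bond and S configuration intact.

Step 5
Reactants: 7 5-[(2S)-2-hydroxypropyl]-2,4,6-trimethylbenzene-1,3-diol
Product: 11 (3S)-3,5,7-trimethylisochroman-1,6,8-triol, via para-quinone methide 8 (not isolated), via isochromandiol 9 (not isolated), via alkoxy quinone methide 10 (not isolated)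
Conditions: DDQ (2.1 equiv), 1,4-dioxane/H2O (10:1), 0 °C → rt
Reagents that add atoms: water, O
Why: DDQ takes a hydride from a methyl group para to a phenolic hydroxyl to give quinone methide 8, the side-chain hydroxyl adds to its exocyclic CH2 with re-aromatisation to isochroman 9, a second DDQ removes the C1–H of 9, now activated by the ring oxygen as well as by the para hydroxyl, and water adds to the resulting quinone methide 10 to give lactol 11. The closest known reactions are the DDQ oxidation of 2,6-disubstituted 4-methylphenols to 4-hydroxybenzaldehydes and the DDQ oxidation of isochromans at C1 with capture by an oxygen nucleophile. The one ring formed, the oxygen ring of the isochroman, closes by a 6-endo-trig oxa-conjugate addition onto the quinone methide. The only new stereocentre is the lactol carbon C1, which is not controlled and need not be, because the anomers interconvert through the open aldehyde and the centre disappears in step 10, while C3 takes no part and stays S. The step needs oxidation at a methyl next to the chain and not at the C2 methyl or the benzylic CH2: the two flanking methyls are related by the mirror plane, so either gives the same product, the C2 methyl is ortho to both hydroxyls and could only give a less favoured ortho-quinone methide, and the CH2 is meta to both. Oxidation beyond the lactol should be limited by the charge of two equivalents and by the aldehyde tautomer of 11, which withdraws electron density from the ring.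

Step 6
Reactants: 12 methyl (R)-3-hydroxybutanoate
Product: 13 methyl (3R)-3-[(tert-butyldimethylsilyl)oxy]butanoate
Conditions: TBSCl, imidazole, DMF, rt
Reagents that add atoms: tert-butyldimethylsilyl chloride, CC(C)(C)[Si](C)(C)Cl
Why: Standard silylation of the secondary alcohol blocks alkoxide-driven retro-aldol and acyl transfer in the two organometallic steps that follow and does not touch the stereocentre.

Step 7
Reactants: 13 methyl (3R)-3-[(tert-butyldimethylsilyl)oxy]butanoate
Product: 14 (3R)-3-[(tert-butyldimethylsilyl)oxy]-N-methoxy-N-methylbutanamide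
Conditions: MeNHOMe·HCl, i-PrMgCl, THF, −20 → 0 °C; sat. aq. NH4Cl
Reagents that add atoms: N,O-dimethylhydroxylamine hydrochloride, CNOC.Cl
Why: Weinreb amide formation by aminolysis of the methyl ester with the chloromagnesium amide made in the flask should proceed below 0 °C without enolising the β-silyloxy ester, so neither elimination nor loss of configuration is expected.

Step 8
Reactants: 14 (3R)-3-[(tert-butyldimethylsilyl)oxy]-N-methoxy-N-methylbutanamide; 15 methyl acetoacetate
Product: 17 methyl (7R)-7-[(tert-butyldimethylsilyl)oxy]-3,5-dioxooctanoate, via acetoacetate dianion 16 (not isolated)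
Conditions: 15 (2.5 equiv), NaH, THF, 0 °C; n-BuLi, 0 °C; then 14, −78 → 0 °C; sat. aq. NH4Cl
Reagents that add atoms: none
Why: Claisen-type C-acylation of the acetoacetate dianion at its terminal carbon by a Weinreb amide should work because the chelated tetrahedral adduct holds back the acidic 3,5-dioxo ester until work-up and the excess of dianion covers any early collapse.

Step 9
Reactants: 17 methyl (7R)-7-[(tert-butyldimethylsilyl)oxy]-3,5-dioxooctanoate
Product: 19 methyl 2-[(2R)-2-methyl-4-oxo-3,4-dihydro-2H-pyran-6-yl]acetate, via hydroxy diketo ester 18 (not isolated)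
Conditions: 48% aq. HF, MeCN, 0 °C → rt
Reagents that add atoms: none
Why: Acidic desilylation frees the δ-hydroxy β-diketone 18, whose hydroxyl can reach only the C3 ketone in a six-membered hemiketal that loses water to the vinylogous ester (cyclodehydration to a 2,3-dihydro-4H-pyran-4-one), and since the C–O bond at the stereocentre is not broken it stays R.

Step 10
Reactants: 11 (3S)-3,5,7-trimethylisochroman-1,6,8-triol; 19 methyl 2-[(2R)-2-methyl-4-oxo-3,4-dihydro-2H-pyran-6-yl]acetate
Product: 22 7-hydroxy-5-[(2S)-2-hydroxypropyl]-6,8-dimethyl-3-[(2R)-2-methyl-4-oxo-3,4-dihydro-2H-pyran-6-yl]-2H-chromen-2-one, via hydroxy aldehyde 20 (not isolated), via arylidene ester 21 (not isolated)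
Conditions: piperidine (20 mol %), AcOH (20 mol %), MeOH, 50 °C
Reagents that add atoms: none
Why: Knoevenagel condensation with lactonisation (coumarin synthesis) should work because the CH2 of 19 is acidified by the ester and, through the enone, by the ring ketone, as in glutaconic and chromone-2-acetic esters; lactol 11 reacts through aldehyde 20, and closure of the Z-arylidene ester 21 by the ortho hydroxyl with loss of methanol is irreversible and should drain the reversible side equilibria, while neither stereocentre takes part.

Compound list
1 | 2,4-dibromomesitylene (1,3-dibromo-2,4,6-trimethylbenzene) | Cc1cc(C)c(Br)c(C)c1Br | starting material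
2 | 1,3-dimethoxy-2,4,6-trimethylbenzene | COc1c(C)cc(C)c(OC)c1C | intermediate
3 | 1-bromo-3,5-dimethoxy-2,4,6-trimethylbenzene | COc1c(C)c(Br)c(C)c(OC)c1C | intermediate
4 | (S)-propylene oxide, (2S)-2-methyloxirane | C[C@H]1CO1 | starting material
5 | (3,5-dimethoxy-2,4,6-trimethylphenyl)magnesium bromide | COc1c(C)c([Mg]Br)c(C)c(OC)c1C | intermediate
6 | (2S)-1-(3,5-dimethoxy-2,4,6-trimethylphenyl)propan-2-ol | COc1c(C)c(C[C@H](C)O)c(C)c(OC)c1C | intermediate
7 | 5-[(2S)-2-hydroxypropyl]-2,4,6-trimethylbenzene-1,3-diol | Cc1c(O)c(C)c(O)c(C)c1C[C@H](C)O | intermediate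
8 | 3-hydroxy-5-[(2S)-2-hydroxypropyl]-2,6-dimethyl-4-methylidenecyclohexa-2,5-dien-1-one | C=C1C(O)=C(C)C(=O)C(C)=C1C[C@H](C)O | intermediate
9 | (3S)-3,5,7-trimethylisochroman-6,8-diol | Cc1c(O)c(C)c(O)c2CO[C@@H](C)Cc12 | intermediate
10 | (3S)-8-hydroxy-3,5,7-trimethyl-3,4-dihydro-6H-isochromen-6-one | CC1=C2C[C@H](C)OC=C2C(O)=C(C)C1=O | intermediate
11 | (3S)-3,5,7-trimethylisochroman-1,6,8-triol (anomers interconvert) | Cc1c(O)c(C)c(O)c2C(O)O[C@@H](C)Cc12 | intermediate
12 | methyl (R)-3-hydroxybutanoate | COC(=O)C[C@@H](C)O | starting material
13 | methyl (3R)-3-[(tert-butyldimethylsilyl)oxy]butanoate | COC(=O)C[C@@H](C)O[Si](C)(C)C(C)(C)C | intermediate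
14 | (3R)-3-[(tert-butyldimethylsilyl)oxy]-N-methoxy-N-methylbutanamide | CON(C)C(=O)C[C@@H](C)O[Si](C)(C)C(C)(C)C | intermediate
15 | methyl acetoacetate | COC(=O)CC(C)=O | starting material
16 | lithium sodium dianion of methyl acetoacetate | [Li+].[Na+].COC(=O)[CH-]C(=O)[CH2-] | intermediate
17 | methyl (7R)-7-[(tert-butyldimethylsilyl)oxy]-3,5-dioxooctanoate | COC(=O)CC(=O)CC(=O)C[C@@H](C)O[Si](C)(C)C(C)(C)C | intermediate
18 | methyl (7R)-7-hydroxy-3,5-dioxooctanoate | COC(=O)CC(=O)CC(=O)C[C@@H](C)O | intermediate
19 | methyl 2-[(2R)-2-methyl-4-oxo-3,4-dihydro-2H-pyran-6-yl]acetate | COC(=O)CC1=CC(=O)C[C@@H](C)O1 | intermediate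
20 | 2,4-dihydroxy-6-[(2S)-2-hydroxypropyl]-3,5-dimethylbenzaldehyde | Cc1c(O)c(C)c(O)c(C=O)c1C[C@H](C)O | intermediate
21 | methyl (2Z)-3-{2,4-dihydroxy-6-[(2S)-2-hydroxypropyl]-3,5-dimethylphenyl}-2-[(2R)-2-methyl-4-oxo-3,4-dihydro-2H-pyran-6-yl]prop-2-enoate | COC(=O)/C(=C\c1c(O)c(C)c(O)c(C)c1C[C@H](C)O)C1=CC(=O)C[C@@H](C)O1 | intermediate
22 | 7-hydroxy-5-[(2S)-2-hydroxypropyl]-6,8-dimethyl-3-[(2R)-2-methyl-4-oxo-3,4-dihydro-2H-pyran-6-yl]-2H-chromen-2-one | Cc1c(O)c(C)c2oc(=O)c(C3=CC(=O)C[C@@H](C)O3)cc2c1C[C@H](C)O | target

Total step count: 10
Longest linear sequence: 6 steps (steps 1 to 5, then step 10); the ester branch is 5 steps (steps 6 to 9, then step 10).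

Steps most likely to fail

Step 5. The oxidation may not stop at the lactol. In its closed form 11 still holds a methyl para to a free hydroxyl and an oxidisable lactol C–H, so further hydride abstraction may run alongside. Attack may also begin at the C2 methyl, which would give mixtures of oxidation states. The fallback sets out from 6. One of its two equivalent methyl ethers is cleaved with NaSEt (DMF, 120 °C), a nucleophilic demethylation that should stop after the first ether, to give 3-[(2S)-2-hydroxypropyl]-5-methoxy-2,4,6-trimethylphenol F1. DDQ (2.1 equiv) in aqueous dioxane then meets the classical 2,6-dialkyl-4-methylphenol case. The single methyl para to the free hydroxyl should be oxidised with the same internal trapping to (3S)-8-methoxy-3,5,7-trimethylisochroman-1,6-diol F2. The second flanking methyl, now para only to a twisted methoxy group, should be left alone. Oxidation at the other chain-flanking methyl would lead to the same end point after demethylation. BCl3 (CH2Cl2, −78 → 0 °C) removes a methyl ether ortho to the aldehyde that the lactol masks, by chelation, and the sequence comes back to the route at 11.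

Step 10. The secondary amine may add to the vinylogous ester of 19 or of the product, with ring opening and re-closure that erodes the C2' configuration. The condensation of the only moderately acidic CH2 with the hindered, phenolate-deactivated aldehyde may also be too slow. The fallback sets out from 11 and 15. The same type of condensation with the far more acidic 15 (piperidine cat., MeOH, rt) should give 3-acetyl-7-hydroxy-5-[(2S)-2-hydroxypropyl]-6,8-dimethyl-2H-chromen-2-one F3. Both hydroxyls are silylated (TBSCl, imidazole, DMF, 40 °C) to its bis(tert-butyldimethylsilyl) ether F4. The lithium enolate of the acetyl group (LiN(SiMe3)2, THF, −78 °C) is C-acylated with Weinreb amide 14 to the silylated β-diketone F5. 48% aq. HF in MeCN then removes the three silyl groups, and the freed δ-hydroxyl closes onto the ketone next to the coumarin, the only six-membered option, with loss of water, which returns to the route at 22. The dihydropyranone is thus formed last, under acid, and never meets an amine.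

Step 4. The secondary borate may ionise or be displaced by bromide under the Lewis acid, possibly with help from the electron-rich ring, which would cost the alcohol or erode its configuration. The fallback sets out from 3. With no alcohol yet present, BBr3 (CH2Cl2, −78 °C → rt) gives 5-bromo-2,4,6-trimethylbenzene-1,3-diol F6. BnBr and K2CO3 in DMF give 1,3-bis(benzyloxy)-5-bromo-2,4,6-trimethylbenzene F7. Grignard formation and CuI-catalysed opening of 4, as in step 3, give (2S)-1-[3,5-bis(benzyloxy)-2,4,6-trimethylphenyl]propan-2-ol F8. Neutral hydrogenolysis (H2, Pd/C, EtOAc, rt) returns to the route at 7 without exposing the carbinol to a Lewis acid.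

Further compounds
F1 | step 5 | 3-[(2S)-2-hydroxypropyl]-5-methoxy-2,4,6-trimethylphenol | COc1c(C)c(O)c(C)c(C[C@H](C)O)c1C
F2 | step 5 | (3S)-8-methoxy-3,5,7-trimethylisochroman-1,6-diol | COc1c(C)c(O)c(C)c2C[C@H](C)OC(O)c12
F3 | step 10 | 3-acetyl-7-hydroxy-5-[(2S)-2-hydroxypropyl]-6,8-dimethyl-2H-chromen-2-one | CC(=O)c1cc2c(C[C@H](C)O)c(C)c(O)c(C)c2oc1=O
F4 | step 10 | 3-acetyl-7-[(tert-butyldimethylsilyl)oxy]-5-{(2S)-2-[(tert-butyldimethylsilyl)oxy]propyl}-6,8-dimethyl-2H-chromen-2-one | CC(=O)c1cc2c(C[C@H](C)O[Si](C)(C)C(C)(C)C)c(C)c(O[Si](C)(C)C(C)(C)C)c(C)c2oc1=O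
F5 | step 10 | (5R)-5-[(tert-butyldimethylsilyl)oxy]-1-[7-[(tert-butyldimethylsilyl)oxy]-5-{(2S)-2-[(tert-butyldimethylsilyl)oxy]propyl}-6,8-dimethyl-2-oxo-2H-chromen-3-yl]hexane-1,3-dione | C[C@@H](O[Si](C)(C)C(C)(C)C)CC(=O)CC(=O)c1cc2c(C[C@H](C)O[Si](C)(C)C(C)(C)C)c(C)c(O[Si](C)(C)C(C)(C)C)c(C)c2oc1=O
F6 | step 4 | 5-bromo-2,4,6-trimethylbenzene-1,3-diol | Cc1c(O)c(C)c(Br)c(C)c1O
F7 | step 4 | 1,3-bis(benzyloxy)-5-bromo-2,4,6-trimethylbenzene | Cc1c(OCc2ccccc2)c(C)c(Br)c(C)c1OCc1ccccc1
F8 | step 4 | (2S)-1-[3,5-bis(benzyloxy)-2,4,6-trimethylphenyl]propan-2-ol | Cc1c(OCc2ccccc2)c(C)c(C[C@H](C)O)c(C)c1OCc1ccccc1
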